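(The numbers in the tables stem from a simulated flask with constants of no real substance; scatter was added.)

**Looking first.** If a plate is to set Q in portions against Q at once, I look first at the rate of J, not at what stands in the flask.

| flask | Q | L | remark | time | volume of the second phase over the first |
|---|---|---|---|---|---|
| alder | 0.11 M (in portions, 4) | 1.2 equiv | run made earlier; portions every 10 min |  |  |
| elm | 0.11 M (in portions, 4) | 2.7 equiv | run made earlier; portions every 10 min |  |  |
| amber | 0.11 M (in portions, 4) | 1.80 equiv | the portions of Q follow each other after 10 min, the first at the start | 4.0 h | 0.50 |
| teal | 0.11 M | 1.80 equiv | everything together at the start | 4.0 h | 0.50 |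

| alder: time / h | alder: J / % | elm: time / h | elm: J / % |
|---|---|---|---|
| 0.417 | 11 | 0.417 | 30 |
| 0.667 | 23 | 0.667 | 42 |
| 1.00 | 22 | 1.00 | 44 |
| 2.00 | 23 | 2.00 | 47 |
| 3.00 | 25 | 3.00 | 44 |
| 5.00 | 24 | 5.00 | 44 |

(standard deviation of a reading: 2 percentage points)

- in percentages every species weighs as the Q in it: one E counts as two
- in the second phase: L; everything else is in the first
- charges count per volume of the first phase; a concentration in a rate is the amount of a species over the volume of its own phase; every rate counts per litre of the first phase
- the numbers in the tables scatter with a standard deviation of 2 percentage points
- on the list of suspects stand: G <-> L; Q + G -> J; G -> D; 2 Q -> E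
- the earlier runs hold the two phases in the same ratio of volumes as the flask asked about

1. which of the two ends with the higher amount of J, in percent of the Q charged ("neither" if they lie within 2 percentage points) (amber / teal / neither)
2. J at the end, in percent of the Q charged, amber
3. J at the end, in percent of the Q charged, teal

**The rate.** As read from elm, J comes at 0.719 h⁻¹ of the charged Q up to the first reading. The rate as read then falls by a factor of 1.50, and after 1.00 h any rise lies within the scatter. Alder and elm read 24% and 44% at their last readings, which I read as 0.181 of a J per L on average.

**The odds.** I read that as a race for G. Its rate into J follows the standing Q, while its rate into D does not. So I carry the capture odds 0.222, the share of L that reaches J over the share that does not, a selectivity factor.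

I reckon that over the 4 steps of feeding, teal holds 1.60 times the Q of a portioned flask, losses aside. On that estimate I scale teal's odds to 0.355. I expect amber at 32.7% and teal at 47.1%, so teal stands higher.

**The forecast.** The forecast says amber, with amber 33% and teal 14%, on this ground: “J is set by competition between first-order capture by G and second-order loss of Q to E”. On teal it parts from my reckoning.

**The result.** The flasks give teal: amber 34.1%, teal 44.1%.

    G ⇌ L, rate k1*([G] - [L]/K1) per volume of the first phase (partition coefficient = 0.670, kL = 2.10 min⁻¹)
    Q + G → J (k = 0.410 L mol⁻¹ min⁻¹)
    G → D (k = 0.0520 min⁻¹)
    2 Q → E (k = 0.350 L mol⁻¹ min⁻¹)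

**One reason.** The way Q goes in makes the gap: with that difference taken away, and teal's charge fed in portions, teal ends at 34.1%. In amber, G goes to D with a half-life of 0.22 h, shorter than the 0.26 h of capture into J with the whole Q counted at once. Teal's odds come out at 0.324 against my 0.355. Scaled by its Q, those odds put a flask like teal at 0.19 M, with the equivalents of L held, at 64.6%, but that flask ends at 51.5%.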